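## Retrosynthetic overview

1. Both C–C bonds of the CH2 bridge are made in one flask from three components. These are 2,6-dihydroxy-4-methoxybutyrophenone, a one-carbon iminium salt, and the enantiopure dearomatised acid (4R)-2-hexanoyl-3,5-dihydroxy-4-methyl-4-prenylcyclohexa-2,5-dienone. The fragment-joining bond is CH2–C6 of the dienone ring.
2. Enabling feature: in the aromatic ring, the C2–OH sits ortho to the bridge-bearing carbon C3, so HO–C2–C3–CH2–N can collapse to the o-quinone methide O=C2–C3=CH2. C3 and C5 of that ring are equivalent. In the dienone ring, the triad C5(OH)=C6(H)–C1(=O) is a vinylogous acid, and its C6 is the only free nucleophilic ring carbon.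
3. Dienone fragment: 2-methylphloroglucinol is C-hexanoylated and the last ring CH is blocked with chlorine. A Pd-catalysed asymmetric dearomative prenylation at the methyl-bearing carbon then sets C4, and zinc removes the chlorine.
4. Aromatic fragment: phloroglucinol is C-butanoylated and then O-methylated selectively at the hydroxyl para to the ketone.
5. No ring is built. Both six-membered carbocycles come from commercial phloroglucinols. The left ring is dearomatised in step 3, and the right ring loses aromaticity only transiently in the key step.

Key step: step 7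

Assumption: the (R,R)-ligand is taken to deliver the required C4 configuration; the sense of induction on this nucleophile must be confirmed by correlation and the (S,S)-ligand used if it is opposite; all enolised triketones are drawn in the tautomer of the target SMILES, and tautomerism does not touch C4.

## Route

Step 1
Reactants: 1 2-methylbenzene-1,3,5-triol (2-methylphloroglucinol); 2 hexanoyl chloride
Product: 3 1-(2,4,6-trihydroxy-3-methylphenyl)hexan-1-one
Conditions: AlCl3 (3.5 equiv), CH2Cl2–PhNO2, 0 to 40 °C; ice/aq. HCl
Reagents that add atoms: none
Why: Friedel–Crafts acylation of a very electron-rich arene whose two free ring CH positions are equivalent, so only one regioisomer can form, and the chelated aryl ketone is deactivated enough for one equivalent of 2 to stop at monoacylation.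

Step 2
Reactants: 3 1-(2,4,6-trihydroxy-3-methylphenyl)hexan-1-one
Product: 4 1-(3-chloro-2,4,6-trihydroxy-5-methylphenyl)hexan-1-one
Conditions: NCS (1.0 equiv), MeCN, 0 °C to rt
Reagents that add atoms: N-chlorosuccinimide, O=C1CCC(=O)N1Cl
Why: Electrophilic aromatic chlorination at the single remaining ring CH, a reaction type well known for acylphloroglucinols; the chlorine is only a blocking group, so that step 3 cannot end in plain aromatic C-prenylation at that carbon.

Step 3
Reactants: 4 1-(3-chloro-2,4,6-trihydroxy-5-methylphenyl)hexan-1-one; 5 3-methylbut-2-en-1-yl acetate (prenyl acetate)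
Product: 6 (4S)-2-chloro-6-hexanoyl-3,5-dihydroxy-4-methyl-4-(3-methylbut-2-en-1-yl)cyclohexa-2,5-dien-1-one
Conditions: Pd2(dba)3·CHCl3 (2.5 mol %), (R,R)-DACH-phenyl bis(2-diphenylphosphinobenzamide) ligand (7.5 mol %), Et3N (2.5 equiv), degassed CH2Cl2, 0 °C to rt; cold aq. citric acid wash
Reagents that add atoms: none
Why: Palladium-catalysed asymmetric allylic alkylation (Tsuji–Trost type) run as an alkylative dearomatisation of a phenoxide, known for substituted phenols and naphthols and in racemic form for acylphloroglucinols: the ammonium phenoxide (O4, para to the ketone) attacks the unsubstituted terminus of the 1,1-dimethylallyl–Pd complex through its methyl-bearing ortho carbon, O-prenylation being reversible under Pd(0), and the new quaternary centre is set by the chiral pocket of the ligand, which can tell the two ring faces apart because the flanks of the reacting carbon differ (free phenoxide next to C–Cl on one side, OH chelated to the hexanoyl C=O on the other).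

Step 4
Reactants: 6 (4S)-2-chloro-6-hexanoyl-3,5-dihydroxy-4-methyl-4-(3-methylbut-2-en-1-yl)cyclohexa-2,5-dien-1-one
Product: 7 (4R)-2-hexanoyl-3,5-dihydroxy-4-methyl-4-(3-methylbut-2-en-1-yl)cyclohexa-2,5-dien-1-one
Conditions: Zn dust (5 equiv), AcOH–THF 1:4, 0 °C to rt
Reagents that add atoms: none
Why: Reductive dehalogenation of an α-chloro-β-dicarbonyl unit with zinc (electron transfer to the keto tautomer, loss of chloride, protonation of the zinc enolate), which should leave the isolated trisubstituted alkene and the enolised triketone alone and cannot touch the quaternary centre (the descriptor changes from S to R only because chlorine leaves the priority order).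

Step 5
Reactants: 8 benzene-1,3,5-triol (phloroglucinol); 9 butanoyl chloride
Product: 10 1-(2,4,6-trihydroxyphenyl)butan-1-one
Conditions: AlCl3 (3.5 equiv), CH2Cl2–PhNO2, 0 to 40 °C; ice/aq. HCl
Reagents that add atoms: none
Why: Friedel–Crafts acylation of phloroglucinol, whose three ring CH positions are equivalent, with the first acyl group deactivating the ring against a second acylation.

Step 6
Reactants: 10 1-(2,4,6-trihydroxyphenyl)butan-1-one
Product: 11 1-(2,6-dihydroxy-4-methoxyphenyl)butan-1-one
Conditions: Me2SO4 (1.0 equiv), K2CO3 (1.0 equiv), acetone, rt to 40 °C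
Reagents that add atoms: dimethyl sulfate, COS(=O)(=O)OC
Why: Williamson-type O-methylation under weak base, in which the 4-OH para to the ketone is the most acidic and the only unchelated, unshielded hydroxyl, so one equivalent of reagent should give mainly the 4-methyl ether.

Step 7
Reactants: 11 1-(2,6-dihydroxy-4-methoxyphenyl)butan-1-one; 12 N,N-dimethylmethyleneiminium iodide (Eschenmoser's salt); 7 (4R)-2-hexanoyl-3,5-dihydroxy-4-methyl-4-(3-methylbut-2-en-1-yl)cyclohexa-2,5-dien-1-one
Product: 15 (4R)-2-[(3-butanoyl-2,4-dihydroxy-6-methoxyphenyl)methyl]-6-hexanoyl-3,5-dihydroxy-4-methyl-4-(3-methylbut-2-en-1-yl)cyclohexa-2,5-dien-1-one (target), via Mannich salt 13 (not isolated), via o-quinone methide 14 (not isolated)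
Conditions: (i) 11, 12 (1.0 equiv), MeCN, 0 °C to rt; (ii) 7 (1.05 equiv) added to the same flask, 60 °C; aq. citric acid work-up
Reagents that add atoms: none
Why: This is a Mannich / amine-loss / Michael relay, the reaction type by which phenolic Mannich bases alkylate cyclic 1,3-diones through o-quinone methides: iminium 12 attacks 11 at C3, which is equivalent to C5, so only one aminomethyl isomer 13 can form, and its ammonium group deactivates the ring against a second attack. On warming, the C2–OH next to the new CH2 pushes out dimethylamine, which is already protonated and hence a good leaving group, and releases o-quinone methide 14 (O=C2–C3=CH2). Carbon C6 of 7, the only unsubstituted ring carbon and the α-carbon of the vinylogous acid C5(OH)=C6–C1(=O), adds to the exocyclic CH2, and rearomatisation of the phenol ring drives formation of the CH2–C6 bond. No ring is closed and no stereocentre is created; C4 of 7 is quaternary, has no pathway for epimerisation and keeps its R configuration. The step needs cross-selectivity over both symmetrical dimers, which is secured because all of the C1 electrophile is bound to 11 before 7 enters the flask and because 7 is by far the best carbon nucleophile present when 14 is released. C- over O-alkylation follows from reversibility of O-attack and the gain in aromaticity, and the dimethylammonium iodide buffer keeps the medium weakly acidic, which should suppress base-induced exchange of the methylene bridge, enaminone formation at the hexanoyl group and cyclodehydration to a xanthene.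

## Compound list

1 | 2-methylbenzene-1,3,5-triol | Cc1c(O)cc(O)cc1O | starting material
2 | hexanoyl chloride | CCCCCC(=O)Cl | starting material
3 | 1-(2,4,6-trihydroxy-3-methylphenyl)hexan-1-one | CCCCCC(=O)c1c(O)cc(O)c(C)c1O | intermediate
4 | 1-(3-chloro-2,4,6-trihydroxy-5-methylphenyl)hexan-1-one | CCCCCC(=O)c1c(O)c(Cl)c(O)c(C)c1O | intermediate
5 | 3-methylbut-2-en-1-yl acetate | CC(=O)OCC=C(C)C | starting material
6 | (4S)-2-chloro-6-hexanoyl-3,5-dihydroxy-4-methyl-4-(3-methylbut-2-en-1-yl)cyclohexa-2,5-dien-1-one | CCCCCC(=O)C1=C(O)[C@](C)(CC=C(C)C)C(O)=C(Cl)C1=O | intermediate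
7 | (4R)-2-hexanoyl-3,5-dihydroxy-4-methyl-4-(3-methylbut-2-en-1-yl)cyclohexa-2,5-dien-1-one | CCCCCC(=O)C1=C(O)[C@](C)(CC=C(C)C)C(O)=CC1=O | intermediate
8 | benzene-1,3,5-triol | Oc1cc(O)cc(O)c1 | starting material
9 | butanoyl chloride | CCCC(=O)Cl | starting material
10 | 1-(2,4,6-trihydroxyphenyl)butan-1-one | CCCC(=O)c1c(O)cc(O)cc1O | intermediate
11 | 1-(2,6-dihydroxy-4-methoxyphenyl)butan-1-one | CCCC(=O)c1c(O)cc(OC)cc1O | intermediate
12 | N,N-dimethylmethyleneiminium iodide | C=[N+](C)C.[I-] | starting material
13 | [(3-butanoyl-2,4-dihydroxy-6-methoxyphenyl)methyl]dimethylammonium iodide | CCCC(=O)c1c(O)cc(OC)c(C[NH+](C)C)c1O.[I-] | intermediate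
14 | 2-butanoyl-3-hydroxy-5-methoxy-6-methylidenecyclohexa-2,4-dien-1-one | CCCC(=O)C1=C(O)C=C(OC)C(=C)C1=O | intermediate
15 | (4R)-2-[(3-butanoyl-2,4-dihydroxy-6-methoxyphenyl)methyl]-6-hexanoyl-3,5-dihydroxy-4-methyl-4-(3-methylbut-2-en-1-yl)cyclohexa-2,5-dien-1-one | CCCCCC(=O)C1=C(O)[C@](C)(CC=C(C)C)C(O)=C(Cc2c(OC)cc(O)c(C(=O)CCC)c2O)C1=O | target

## Step count and risks

Total step count: 7. Longest linear sequence: 5 (steps 1, 2, 3, 4 and 7).

**Step 3.** Three things may go wrong:
- poor facial discrimination on a flat, nearly symmetric phenoxide;
- attack at the substituted allyl terminus (reverse prenylation);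
- an O-prenyl ether that fails to re-ionise.

The fallback replaces asymmetric catalysis by resolution and sets out from 4. Alkylative dearomatisation with prenyl bromide and aqueous KOH at 0 °C should give the racemic chloro dienone F1. Zinc in acetic acid, as in step 4, should then give the racemic vinylogous acid F2. Preparative supercritical-fluid chromatography on a polysaccharide chiral phase separates 7 from its S enantiomer F3. The route is rejoined at 7.

**Step 7.** Three things may go wrong:
- double aminomethylation of 11;
- sluggish loss of the amine from the salt;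
- reversible cleavage of the bridge, which redistributes the methylene group into symmetrical dimers.

The fallback fixes the bridge carbon on the aromatic ring at the aldehyde level and sets out from 11. Vilsmeier–Haack formylation (POCl3, DMF) at one of the two equivalent ring CH positions should give 3-butanoyl-2,4-dihydroxy-6-methoxybenzaldehyde F4. A proline-catalysed three-component reductive alkylation follows, with 7 and the diethyl Hantzsch ester in CH2Cl2 at rt. It proceeds by Knoevenagel condensation to the arylidene trione F5, which is reduced in the flask by hydride transfer. The same CH–C6 bond is formed, no free one-carbon electrophile is ever present, and the route is rejoined at 15.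

**Step 4.** Two things may go wrong:
- incomplete cleavage of the C–Cl bond of the strongly enolised chloride;
- acid-promoted addition of an enol hydroxyl to the prenyl double bond.

The fallback changes the blocking group and sets out from 3. Vilsmeier–Haack formylation of the free ring CH should give 3-hexanoyl-2,4,6-trihydroxy-5-methylbenzaldehyde F6. The palladium-catalysed prenylation of step 3 with 5 then gives the formyl dienone F7. The formyl group is the most electrophilic and least hindered carbonyl of that tricarbonylmethane unit, and it is removed by retro-Claisen cleavage with K2CO3 in aqueous MeOH at rt. The route is rejoined at 7.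

## Further compounds

F1 | step 3 | rac-2-chloro-6-hexanoyl-3,5-dihydroxy-4-methyl-4-(3-methylbut-2-en-1-yl)cyclohexa-2,5-dien-1-one | CCCCCC(=O)C1=C(O)C(C)(CC=C(C)C)C(O)=C(Cl)C1=O
F2 | step 3 | rac-2-hexanoyl-3,5-dihydroxy-4-methyl-4-(3-methylbut-2-en-1-yl)cyclohexa-2,5-dien-1-one | CCCCCC(=O)C1=C(O)C(C)(CC=C(C)C)C(O)=CC1=O
F3 | step 3 | (4S)-2-hexanoyl-3,5-dihydroxy-4-methyl-4-(3-methylbut-2-en-1-yl)cyclohexa-2,5-dien-1-one | CCCCCC(=O)C1=C(O)[C@@](C)(CC=C(C)C)C(O)=CC1=O
F4 | step 7 | 3-butanoyl-2,4-dihydroxy-6-methoxybenzaldehyde | CCCC(=O)c1c(O)cc(OC)c(C=O)c1O
F5 | step 7 | (S)-arylidene trione, Knoevenagel adduct of 7 and F4 (transient, C=C geometry not defined) | CCCCCC(=O)C1=C(O)[C@](C)(CC=C(C)C)C(=O)C(=Cc2c(OC)cc(O)c(C(=O)CCC)c2O)C1=O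
F6 | step 4 | 3-hexanoyl-2,4,6-trihydroxy-5-methylbenzaldehyde | CCCCCC(=O)c1c(O)c(C=O)c(O)c(C)c1O
F7 | step 4 | (3R)-5-hexanoyl-2,4-dihydroxy-3-methyl-3-(3-methylbut-2-en-1-yl)-6-oxocyclohexa-1,4-diene-1-carbaldehyde | CCCCCC(=O)C1=C(O)[C@](C)(CC=C(C)C)C(O)=C(C=O)C1=O
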